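In the scheme under suspicion each product molecule costs one partner and one substrate, and each quenched reagent costs one partner. The quench follows its own clock, but once the protic impurity is consumed you can divide the rate of partner loss by the rate of conversion and time drops out: from then on [partner] falls along conversion on a fixed line, apart from the trace taken by a catalyst charged at 0.1 mol%.

the same everywhere: free catalyst 0.1 mol%

|  | left-handed substrate | right-handed substrate | partner | protic impurity | remark |
|---|---|---|---|---|---|
| summer | 1 M | 1 M | 0.80 equiv | 0.10 M | run made earlier |
| midnight | 1 M | 1 M | 1.8 equiv | 0.10 M | run made earlier |
| flask | 1.0 M | 1.0 M | 1.20 equiv | 0.100 M |  |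

- summer (time / min: left-handed product / %, left-handed substrate / %): 15.0: 5.0, 45.6; 40.0: 6.1, 43.3; 80.0: 14.6, 38.2; 120: 17.4, 32.8
- midnight (time / min: left-handed product / %, left-handed substrate / %): 15.0: 3.5, 46.1; 40.0: 11.1, 38.5; 80.0: 21.0, 28.7; 120: 25.7, 23.6

(scatter of a reading: 1 percentage point)

1. factor on the rate of making left-handed product when 50% of the left-handed substrate and right-handed substrate together are converted if partner is charged twice over
2. factor on the rate when 50% of the left-handed substrate and right-handed substrate together are converted if free catalyst is charged at 0.5 mol% instead

- free catalyst is single-handed; left-handed substrate and right-handed substrate are mirror images of each other, charged as a racemate, each of them at the stated concentration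
- the numbers in the tables scatter by 1 percentage point (one standard deviation)
- on the list of suspects stand: free catalyst + left-handed substrate <-> catalyst intermediate A; partner + catalyst intermediate A -> free catalyst + left-handed product; free catalyst + right-handed substrate <-> catalyst intermediate B; partner + protic impurity -> quenched reagent; partner + catalyst intermediate B -> free catalyst + right-handed product; partner + free catalyst -> spent catalyst
- no earlier run changes the charge of free catalyst; that part of a forecast is a guess

Now climb the ladder of rates, fastest first. Read as first order, left-handed substrate in the midnight run decays at 0.00638 min⁻¹. At this loading that is about one turnover per catalyst every 0.157 min, far shorter than the wait for the first reading, so you should expect the catalyst forms to have settled by then. Next comes the substrate itself, with a half-life of 109 min at midnight and 221 min in the summer run.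

The last rung is the reach, 55.0% for the flask: the conversion at which the partner charged, less the protic impurity's share, is used up. It stands below full conversion, which makes partner the limiting reagent. The reach is 35.0% for summer and 85.0% for midnight.

At 50% conversion the same line leaves the flask 0.100 M of partner, and doubling the charge leaves 1.30 M. By my reckoning a rate first order in partner would therefore rise 13.0-fold, and one proportional to catalyst 5.00-fold.

The forecast gave 8.5 (range 4.5 to 13.5), holding that “the dependence on partner is sublinear”, and 5.2 (range 4.5 to 6.8) for the catalyst.

The simulation gives 7.25 for doubled partner, whose reach of 115% lies above full conversion, and 6.38 for the catalyst.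

    free catalyst + left-handed substrate ⇌ catalyst intermediate A (K = 0.527 M⁻¹, k = 0.821 M⁻¹ s⁻¹)
    partner + catalyst intermediate A → free catalyst + left-handed product (k = 2.60 M⁻¹ s⁻¹)
    free catalyst + right-handed substrate ⇌ catalyst intermediate B (K = 5.32 M⁻¹, k = 1.45 M⁻¹ s⁻¹)
    partner + protic impurity → quenched reagent (k = 0.00115 M⁻¹ s⁻¹)
    partner + catalyst intermediate B → free catalyst + right-handed product (k = 0.0362 M⁻¹ s⁻¹)
    partner + free catalyst → spent catalyst (k = 7.28 × 10⁻⁵ M⁻¹ s⁻¹)

At 0.775 h in the flask, partner has a half-life of 2.5 h through the left-handed route, shorter than the 7.0 h through the right-handed route, so at that moment the left-handed route uses partner 2.84 times as fast. After 20.0 h, with partner at 0.261% of its charge, the flask holds 39.8% left-handed product and 15.0% right-handed product, together 54.8% against a reach of 55.0%.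

(The readings are simulated with constants of no real substance; the scatter is artificial.)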